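The A ring carries O1 on C8a para to the C6 oxygen, C4 on the neighbouring C4a, an unsubstituted C5 and methoxy groups on C7 and C8. This is the pattern a Dötz benzannulation delivers when O1 is the carbene alkoxy oxygen, so the route disconnects C4a–C8a, C5–C6 and C6–C7. One thermal operation on a pentacarbonylchromium carbene bearing an (E)-1,2-dimethoxyvinyl group and, on oxygen, a (2S,3R)-2-aryl-3-silyloxypent-4-ynyl chain should close the pyran ring and the A ring together. C3 and C4 are set beforehand by an Evans syn aldol; methylation and two deprotections finish the synthesis.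

Key step: step 11

Assumption: the pure E isomer of 1,2-dimethoxyethene is used (bought or fractionated from the commercial E/Z mixture), because its α-lithio derivative has lithium syn to the β-methoxy group and should resist anti-elimination to methoxyethyne; chromium carbonyl ligands are written as Cr=C=O in the SMILES.

Step 1
Reactants: 1 2,3-dimethoxy-1,4-benzoquinone
Product: 3 1,4-bis(benzyloxy)-2,3-dimethoxybenzene, via 2,3-dimethoxyhydroquinone 2 (not isolated)
Conditions: Na2S2O4, THF/H2O, rt; extract, concentrate under Ar; then BnBr, K2CO3, DMF, 60 °C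
Reagents that add atoms: benzyl bromide, BrCc1ccccc1
Why: Dithionite reduction of the quinone followed by Williamson O-benzylation of both phenols should give the symmetric diether, with no regiochemical question.

Step 2
Reactants: 3 1,4-bis(benzyloxy)-2,3-dimethoxybenzene
Product: 4 1,4-bis(benzyloxy)-5-bromo-2,3-dimethoxybenzene
Conditions: NBS (1.0 equiv), MeCN, 0 °C → rt
Reagents that add atoms: N-bromosuccinimide, O=C1CCC(=O)N1Br
Why: Electrophilic aromatic bromination can only attack the two equivalent free ring positions, and the first bromine deactivates the ring enough for one equivalent of NBS to stop at the monobromide.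

Step 3
Reactants: 4 1,4-bis(benzyloxy)-5-bromo-2,3-dimethoxybenzene; 5 bromo(2-tert-butoxy-2-oxoethyl)zinc (Reformatsky reagent of tert-butyl bromoacetate, THF solution)
Product: 6 tert-butyl 2-[2,5-bis(benzyloxy)-3,4-dimethoxyphenyl]acetate
Conditions: Pd(dba)2 (2 mol%), Q-Phos (2 mol%), THF, rt → 60 °C
Reagents that add atoms: none
Why: Palladium-catalysed α-arylation of a zinc ester enolate (Negishi-type coupling of a Reformatsky reagent) is non-basic, tolerates electron-rich ortho-alkoxy aryl bromides and should stop at monoarylation.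

Step 4
Reactants: 6 tert-butyl 2-[2,5-bis(benzyloxy)-3,4-dimethoxyphenyl]acetate
Product: 7 2-[2,5-bis(benzyloxy)-3,4-dimethoxyphenyl]acetic acid
Conditions: TFA/CH2Cl2 (1:4), 0 °C → rt
Reagents that add atoms: none
Why: Acidolysis of the tert-butyl ester with loss of isobutene should free the acid under conditions that aryl benzyl and methyl ethers survive at room temperature.

Step 5
Reactants: 7 2-[2,5-bis(benzyloxy)-3,4-dimethoxyphenyl]acetic acid; 8 (R)-4-benzyloxazolidin-2-one
Product: 10 (R)-4-benzyl-3-{2-[2,5-bis(benzyloxy)-3,4-dimethoxyphenyl]acetyl}oxazolidin-2-one, via mixed pivalic anhydride 9 (not isolated)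
Conditions: PivCl, Et3N, THF, −20 °C; then 8, LiCl, −20 °C → rt
Reagents that add atoms: pivaloyl chloride, CC(C)(C)C(Cl)=O (acyl group retained only in 9)
Why: N-Acylation of the oxazolidinone through the mixed pivalic anhydride with LiCl/Et3N activation occurs at the less hindered arylacetyl carbonyl and avoids the ketene pathway of arylacetyl chlorides.

Step 6
Reactants: 10 (R)-4-benzyl-3-{2-[2,5-bis(benzyloxy)-3,4-dimethoxyphenyl]acetyl}oxazolidin-2-one; 11 3-(trimethylsilyl)propynal
Product: 13 (4R)-4-benzyl-3-[(2R,3R)-2-[2,5-bis(benzyloxy)-3,4-dimethoxyphenyl]-3-hydroxy-5-(trimethylsilyl)pent-4-ynoyl]oxazolidin-2-one, via Z-dibutylboron enolate 12 (not isolated)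
Conditions: Bu2BOTf, iPr2NEt, CH2Cl2, −78 → 0 °C; then 11, −78 → 0 °C; pH 7 buffer, MeOH, H2O2, 0 °C
Reagents that add atoms: dibutylboron triflate, CCCCB(CCCC)OS(=O)(=O)C(F)(F)F (boron retained only in 12)
Why: In this Evans syn aldol the Z boron enolate reacts through a Zimmerman–Traxler chair in which the aldehyde approaches the face away from the benzyl group of the (R)-auxiliary, which should set both centres as (2R,3R) with aryl and hydroxyl syn, the arrangement that becomes trans-3,4 in the chroman.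

Step 7
Reactants: 13 (4R)-4-benzyl-3-[(2R,3R)-2-[2,5-bis(benzyloxy)-3,4-dimethoxyphenyl]-3-hydroxy-5-(trimethylsilyl)pent-4-ynoyl]oxazolidin-2-one
Product: 14 (4R)-4-benzyl-3-[(2R,3R)-2-[2,5-bis(benzyloxy)-3,4-dimethoxyphenyl]-3-[(tert-butyldimethylsilyl)oxy]-5-(trimethylsilyl)pent-4-ynoyl]oxazolidin-2-one
Conditions: TBSOTf, 2,6-lutidine, CH2Cl2, −78 → 0 °C
Reagents that add atoms: tert-butyldimethylsilyl triflate, CC(C)(C)[Si](C)(C)OS(=O)(=O)C(F)(F)F
Why: O-Silylation with a silyl triflate and a hindered pyridine base is fast at low temperature and too weakly basic to cause retro-aldol cleavage or epimerisation of the α-aryl centre.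

Step 8
Reactants: 14 (4R)-4-benzyl-3-[(2R,3R)-2-[2,5-bis(benzyloxy)-3,4-dimethoxyphenyl]-3-[(tert-butyldimethylsilyl)oxy]-5-(trimethylsilyl)pent-4-ynoyl]oxazolidin-2-one
Product: 16 (2S,3R)-2-[2,5-bis(benzyloxy)-3,4-dimethoxyphenyl]-3-[(tert-butyldimethylsilyl)oxy]pent-4-yn-1-ol, via C-silylated alkynol 15 (not isolated)
Conditions: LiBH4, MeOH (1 equiv), THF, 0 °C; then MeOH, K2CO3, 0 °C → rt
Reagents that add atoms: none
Why: Reductive cleavage of the imide by LiBH4 at the exocyclic carbonyl gives the primary alcohol and ends the acidity of the α-aryl centre (its descriptor changes to S only through CIP priorities), and the subsequent carbonate methanolysis cleaves the C(sp)–Si bond while the secondary O-silyl ether stays.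

Step 9
Reactants: 17 (E)-1,2-dimethoxyethene; 18 chromium hexacarbonyl
Product: 21 tetramethylammonium pentacarbonyl[(E)-2,3-dimethoxy-1-oxidoprop-2-en-1-ylidene]chromate, via (E)-1,2-dimethoxyvinyllithium 19 (not isolated), via lithium acylchromate 20 (not isolated)
Conditions: t-BuLi, THF, −78 °C; then Cr(CO)6, THF/Et2O, −78 °C → rt; then Me4NBr, degassed H2O, 0 °C
Reagents that add atoms: tert-butyllithium, [Li]C(C)(C)C (lithium retained only in 19 and 20); tetramethylammonium bromide, C[N+](C)(C)C.[Br-]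
Why: In this Fischer carbene synthesis, α-lithiation of the enol ether with retention of alkene geometry and addition of the vinyllithium to a CO ligand give the acylchromate, and cation metathesis should give the storable tetramethylammonium salt.

Step 10
Reactants: 21 tetramethylammonium pentacarbonyl[(E)-2,3-dimethoxy-1-oxidoprop-2-en-1-ylidene]chromate; 16 (2S,3R)-2-[2,5-bis(benzyloxy)-3,4-dimethoxyphenyl]-3-[(tert-butyldimethylsilyl)oxy]pent-4-yn-1-ol
Product: 23 pentacarbonyl{[(2S,3R)-2-[2,5-bis(benzyloxy)-3,4-dimethoxyphenyl]-3-[(tert-butyldimethylsilyl)oxy]pent-4-yn-1-yl]oxy}[(E)-1,2-dimethoxyvinyl]carbene chromium(0), via acetoxycarbene complex 22 (not isolated)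
Conditions: AcBr (slight excess of 21 and AcBr over 16), CH2Cl2, −40 °C; then 16, −40 → −10 °C; cold filtration through silica, used at once
Reagents that add atoms: acetyl bromide, CC(Br)=O (acetyl retained only in 22)
Why: O-Acylation of the acylate gives a strongly electrophilic acyloxycarbene, which the primary alcohol attacks at the carbene carbon in an addition–elimination (alcoholysis of an acyloxycarbene) at low temperature, leaving both stereocentres and the terminal alkyne untouched.

Step 11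
Reactants: 23 pentacarbonyl{[(2S,3R)-2-[2,5-bis(benzyloxy)-3,4-dimethoxyphenyl]-3-[(tert-butyldimethylsilyl)oxy]pent-4-yn-1-yl]oxy}[(E)-1,2-dimethoxyvinyl]carbene chromium(0)
Product: 24 (3S,4R)-3-[2,5-bis(benzyloxy)-3,4-dimethoxyphenyl]-4-[(tert-butyldimethylsilyl)oxy]-7,8-dimethoxychroman-6-ol
Conditions: THF (0.01 M), 55 °C, Ar; then air, rt
Reagents that add atoms: none
Why: Warming expels a cis-CO (the β-methoxy group, cis to the carbene carbon, can hold the vacant site), the tethered alkyne inserts so that carbene carbon C8a bonds to the internal alkyne carbon C4a, CO inserts at the new carbene carbon C5 to give the chromium-bound dienylketene (C6), and 6π-electrocyclisation onto the vinyl β-carbon C7 followed by enolisation gives the C6 phenol, which air frees from chromium. The closest known reaction type is the intramolecular Dötz benzannulation of alkoxy(alkenyl)carbene chromium complexes whose alkyne is tethered through the carbene oxygen. The pyran ring closes in the insertion step as an exo-dig closure of the six-membered O1–C2–C3–C4–C4a–C8a ring, and the A ring closes by the disrotatory electrocyclisation that forms C6–C7 after CO insertion has formed C5–C6. No stereocentre is created, and C3 and C4 sit in the tether under neutral thermal conditions, so they should pass unchanged. The step needs regiocontrol of alkyne insertion and phenol formation in preference to furan or cyclopentannulation products: the three-atom tether allows only the C8a–C4a union (the reverse mode would need a seven-membered ring), it holds C5 and C8 cis on the new C4a=C8a bond as the electrocyclisation requires, and a chromium alkenyl carbene in THF favours CO insertion. The terminal alkyne leaves C5 unsubstituted and the vinyl group delivers C7 and C8 with their methoxy groups in place.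

Step 12
Reactants: 24 (3S,4R)-3-[2,5-bis(benzyloxy)-3,4-dimethoxyphenyl]-4-[(tert-butyldimethylsilyl)oxy]-7,8-dimethoxychroman-6-ol
Product: 25 (3S,4R)-3-[2,5-bis(benzyloxy)-3,4-dimethoxyphenyl]-4-[(tert-butyldimethylsilyl)oxy]-6,7,8-trimethoxychroman
Conditions: MeI, K2CO3, DMF, rt, Ar
Reagents that add atoms: iodomethane, CI
Why: Williamson O-methylation of the only free phenol under carbonate conditions should leave the silyl and benzyl ethers intact.

Step 13
Reactants: 25 (3S,4R)-3-[2,5-bis(benzyloxy)-3,4-dimethoxyphenyl]-4-[(tert-butyldimethylsilyl)oxy]-6,7,8-trimethoxychroman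
Product: 26 (3S,4R)-3-[2,5-bis(benzyloxy)-3,4-dimethoxyphenyl]-6,7,8-trimethoxychroman-4-ol
Conditions: TBAF, THF, 0 °C → rt
Reagents that add atoms: none
Why: Fluoride-mediated desilylation cleaves the Si–O bond without acid, so the activated benzylic C4–O bond should not ionise and the configuration at C4 is kept.

Step 14
Reactants: 26 (3S,4R)-3-[2,5-bis(benzyloxy)-3,4-dimethoxyphenyl]-6,7,8-trimethoxychroman-4-ol
Product: 27 (3S,4R)-3-(2,5-dihydroxy-3,4-dimethoxyphenyl)-6,7,8-trimethoxychroman-4-ol (CNP0111047.1)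
Conditions: H2 (1 atm), 10% Pd/C, EtOAc, rt; filtration and concentration under Ar
Reagents that add atoms: none
Why: Catalytic hydrogenolysis of aryl benzyl ethers in a neutral aprotic solvent is much faster than hydrogenolysis of a secondary benzylic alcohol, and the absence of acid should prevent cyclisation of the 2'-phenol onto C4.

Compound list
1 | 2,3-dimethoxy-1,4-benzoquinone | COC1=C(OC)C(=O)C=CC1=O | starting material
2 | 2,3-dimethoxybenzene-1,4-diol | COc1c(O)ccc(O)c1OC | intermediate
3 | 1,4-bis(benzyloxy)-2,3-dimethoxybenzene | COc1c(OCc2ccccc2)ccc(OCc2ccccc2)c1OC | intermediate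
4 | 1,4-bis(benzyloxy)-5-bromo-2,3-dimethoxybenzene | COc1c(OCc2ccccc2)cc(Br)c(OCc2ccccc2)c1OC | intermediate
5 | bromo(2-tert-butoxy-2-oxoethyl)zinc | Br[Zn]CC(=O)OC(C)(C)C | starting material
6 | tert-butyl 2-[2,5-bis(benzyloxy)-3,4-dimethoxyphenyl]acetate | COc1c(OCc2ccccc2)cc(CC(=O)OC(C)(C)C)c(OCc2ccccc2)c1OC | intermediate
7 | 2-[2,5-bis(benzyloxy)-3,4-dimethoxyphenyl]acetic acid | COc1c(OCc2ccccc2)cc(CC(=O)O)c(OCc2ccccc2)c1OC | intermediate
8 | (R)-4-benzyloxazolidin-2-one | O=C1N[C@H](Cc2ccccc2)CO1 | starting material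
9 | 2-[2,5-bis(benzyloxy)-3,4-dimethoxyphenyl]acetic pivalic anhydride | COc1c(OCc2ccccc2)cc(CC(=O)OC(=O)C(C)(C)C)c(OCc2ccccc2)c1OC | intermediate
10 | (R)-4-benzyl-3-{2-[2,5-bis(benzyloxy)-3,4-dimethoxyphenyl]acetyl}oxazolidin-2-one | COc1c(OCc2ccccc2)cc(CC(=O)N2[C@H](Cc3ccccc3)COC2=O)c(OCc2ccccc2)c1OC | intermediate
11 | 3-(trimethylsilyl)propynal | C[Si](C)(C)C#CC=O | starting material
12 | (Z)-O-dibutylboron enolate of imide 10 | CCCCB(CCCC)O/C(=C\c1cc(OCc2ccccc2)c(OC)c(OC)c1OCc1ccccc1)N1[C@H](Cc2ccccc2)COC1=O | intermediate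
13 | (4R)-4-benzyl-3-[(2R,3R)-2-[2,5-bis(benzyloxy)-3,4-dimethoxyphenyl]-3-hydroxy-5-(trimethylsilyl)pent-4-ynoyl]oxazolidin-2-one | O=C(N1[C@H](Cc2ccccc2)COC1=O)[C@H](c1cc(OCc2ccccc2)c(OC)c(OC)c1OCc1ccccc1)[C@@H](O)C#C[Si](C)(C)C | intermediate
14 | (4R)-4-benzyl-3-[(2R,3R)-2-[2,5-bis(benzyloxy)-3,4-dimethoxyphenyl]-3-[(tert-butyldimethylsilyl)oxy]-5-(trimethylsilyl)pent-4-ynoyl]oxazolidin-2-one | O=C(N1[C@H](Cc2ccccc2)COC1=O)[C@H](c1cc(OCc2ccccc2)c(OC)c(OC)c1OCc1ccccc1)[C@@H](O[Si](C)(C)C(C)(C)C)C#C[Si](C)(C)C | intermediate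
15 | (2S,3R)-2-[2,5-bis(benzyloxy)-3,4-dimethoxyphenyl]-3-[(tert-butyldimethylsilyl)oxy]-5-(trimethylsilyl)pent-4-yn-1-ol | OC[C@H](c1cc(OCc2ccccc2)c(OC)c(OC)c1OCc1ccccc1)[C@H](C#C[Si](C)(C)C)O[Si](C)(C)C(C)(C)C | intermediate
16 | (2S,3R)-2-[2,5-bis(benzyloxy)-3,4-dimethoxyphenyl]-3-[(tert-butyldimethylsilyl)oxy]pent-4-yn-1-ol | OC[C@H](c1cc(OCc2ccccc2)c(OC)c(OC)c1OCc1ccccc1)[C@H](C#C)O[Si](C)(C)C(C)(C)C | intermediate
17 | (E)-1,2-dimethoxyethene | CO/C=C/OC | starting material
18 | chromium hexacarbonyl | O=C=[Cr](=C=O)(=C=O)(=C=O)(=C=O)=C=O | starting material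
19 | (E)-1,2-dimethoxyvinyllithium | [Li]/C(OC)=C\OC | intermediate
20 | lithium pentacarbonyl[(E)-2,3-dimethoxy-1-oxidoprop-2-en-1-ylidene]chromate | [Li+].[O-]C(=[Cr](=C=O)(=C=O)(=C=O)(=C=O)=C=O)/C(OC)=C\OC | intermediate
21 | tetramethylammonium pentacarbonyl[(E)-2,3-dimethoxy-1-oxidoprop-2-en-1-ylidene]chromate | C[N+](C)(C)C.[O-]C(=[Cr](=C=O)(=C=O)(=C=O)(=C=O)=C=O)/C(OC)=C\OC | intermediate
22 | pentacarbonyl[acetoxy((E)-1,2-dimethoxyvinyl)carbene]chromium(0) | CC(=O)OC(=[Cr](=C=O)(=C=O)(=C=O)(=C=O)=C=O)/C(OC)=C\OC | intermediate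
23 | pentacarbonyl{[(2S,3R)-2-[2,5-bis(benzyloxy)-3,4-dimethoxyphenyl]-3-[(tert-butyldimethylsilyl)oxy]pent-4-yn-1-yl]oxy}[(E)-1,2-dimethoxyvinyl]carbene chromium(0) | O=C=[Cr](=C=O)(=C=O)(=C=O)(=C=O)=C(OC[C@H](c1cc(OCc2ccccc2)c(OC)c(OC)c1OCc1ccccc1)[C@H](C#C)O[Si](C)(C)C(C)(C)C)/C(OC)=C\OC | intermediate
24 | (3S,4R)-3-[2,5-bis(benzyloxy)-3,4-dimethoxyphenyl]-4-[(tert-butyldimethylsilyl)oxy]-7,8-dimethoxychroman-6-ol (trans) | Oc1cc2c(c(OC)c1OC)OC[C@H](c3cc(OCc4ccccc4)c(OC)c(OC)c3OCc5ccccc5)[C@H]2O[Si](C)(C)C(C)(C)C | intermediate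
25 | (3S,4R)-3-[2,5-bis(benzyloxy)-3,4-dimethoxyphenyl]-4-[(tert-butyldimethylsilyl)oxy]-6,7,8-trimethoxychroman | COc1cc2c(c(OC)c1OC)OC[C@H](c3cc(OCc4ccccc4)c(OC)c(OC)c3OCc5ccccc5)[C@H]2O[Si](C)(C)C(C)(C)C | intermediate
26 | (3S,4R)-3-[2,5-bis(benzyloxy)-3,4-dimethoxyphenyl]-6,7,8-trimethoxychroman-4-ol | COc1cc2c(c(OC)c1OC)OC[C@H](c3cc(OCc4ccccc4)c(OC)c(OC)c3OCc5ccccc5)[C@H]2O | intermediate
27 | (3S,4R)-3-(2,5-dihydroxy-3,4-dimethoxyphenyl)-6,7,8-trimethoxychroman-4-ol (trans) | COc1cc2c(c(OC)c1OC)OC[C@H](c1cc(O)c(OC)c(OC)c1O)[C@H]2O | target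

Total step count: 14. Longest linear sequence: 13 steps (steps 1–8 and 10–14); step 9 is a one-step side branch that joins at step 10.

Steps most likely to fail

Step 11. After alkyne insertion the vinylcarbene or vinylketene may be diverted (cyclisation without CO insertion, or decomposition of the electron-rich carbene before the alkyne engages), so that the two rings do not close cleanly. The fallback buys the A ring preformed and closes only the pyran ring; it sets out from imide 10 and comes back at 25. Allylation of 2-hydroxy-3,4,5-trimethoxybenzaldehyde (allyl bromide, K2CO3, DMF) should give 2-(allyloxy)-3,4,5-trimethoxybenzaldehyde F1. An Evans syn aldol of 10 with this aldehyde under the conditions of step 6 should give the (2R,3R) aldol adduct F2. Silylation (TBSOTf, 2,6-lutidine) should give the silyl ether F3, and LiBH4 reduction the primary alcohol F4. Deallylation (Pd(PPh3)4, morpholine) should give the phenol F5. Mitsunobu etherification (PPh3, DIAD, THF) between the phenol oxygen (O1) and the primary carbinol carbon (C2) should then close the chroman and deliver 25 with C3 and C4 unchanged.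

Step 10. The acetoxycarbene may decompose thermally before the β-branched alcohol exchanges, or the alkoxycarbene may begin to react during isolation. The fallback reverses the polarity of the O–C bond formation; it sets out from 16 and comes back at 23. Triflation of 16 (Tf2O, 2,6-di-tert-butyl-4-methylpyridine, CH2Cl2, −78 °C) should give the primary triflate F6, which is kept cold and used to O-alkylate acylate 21 (CH2Cl2, −40 → 0 °C), the classical hard-alkylation entry to alkoxycarbene complexes.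

Step 14. Hydrogenolysis may go on to cleave the activated benzylic C4–O bond, and the liberated hydroquinone may oxidise during catalyst removal. The fallback keeps C4–O masked during the reductive step; it sets out from 25 and comes back at 27. Hydrogenolysis of 25 (H2, Pd/C, EtOAc) should give the silyl-protected hydroquinone F7, and desilylation with acetic acid-buffered TBAF in degassed THF under argon should then give 27 directly.

Further compounds
F1 | step 11 | 2-(allyloxy)-3,4,5-trimethoxybenzaldehyde | C=CCOc1c(C=O)cc(OC)c(OC)c1OC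
F2 | step 11 | (4R)-3-[(2R,3R)-3-[2-(allyloxy)-3,4,5-trimethoxyphenyl]-2-[2,5-bis(benzyloxy)-3,4-dimethoxyphenyl]-3-hydroxypropanoyl]-4-benzyloxazolidin-2-one | O=C(N1[C@H](Cc2ccccc2)COC1=O)[C@H](c1cc(OCc2ccccc2)c(OC)c(OC)c1OCc1ccccc1)[C@@H](O)c1cc(OC)c(OC)c(OC)c1OCC=C
F3 | step 11 | (4R)-3-[(2R,3R)-3-[2-(allyloxy)-3,4,5-trimethoxyphenyl]-2-[2,5-bis(benzyloxy)-3,4-dimethoxyphenyl]-3-[(tert-butyldimethylsilyl)oxy]propanoyl]-4-benzyloxazolidin-2-one | O=C(N1[C@H](Cc2ccccc2)COC1=O)[C@H](c1cc(OCc2ccccc2)c(OC)c(OC)c1OCc1ccccc1)[C@@H](O[Si](C)(C)C(C)(C)C)c1cc(OC)c(OC)c(OC)c1OCC=C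
F4 | step 11 | (2S,3R)-3-[2-(allyloxy)-3,4,5-trimethoxyphenyl]-2-[2,5-bis(benzyloxy)-3,4-dimethoxyphenyl]-3-[(tert-butyldimethylsilyl)oxy]propan-1-ol | OC[C@H](c1cc(OCc2ccccc2)c(OC)c(OC)c1OCc1ccccc1)[C@@H](O[Si](C)(C)C(C)(C)C)c1cc(OC)c(OC)c(OC)c1OCC=C
F5 | step 11 | 6-[(1R,2S)-2-[2,5-bis(benzyloxy)-3,4-dimethoxyphenyl]-1-[(tert-butyldimethylsilyl)oxy]-3-hydroxypropyl]-2,3,4-trimethoxyphenol | OC[C@H](c1cc(OCc2ccccc2)c(OC)c(OC)c1OCc1ccccc1)[C@@H](O[Si](C)(C)C(C)(C)C)c1cc(OC)c(OC)c(OC)c1O
F6 | step 10 | (2S,3R)-2-[2,5-bis(benzyloxy)-3,4-dimethoxyphenyl]-3-[(tert-butyldimethylsilyl)oxy]pent-4-yn-1-yl trifluoromethanesulfonate | FC(F)(F)S(=O)(=O)OC[C@H](c1cc(OCc2ccccc2)c(OC)c(OC)c1OCc1ccccc1)[C@H](C#C)O[Si](C)(C)C(C)(C)C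
F7 | step 14 | 2-[(3S,4R)-4-[(tert-butyldimethylsilyl)oxy]-6,7,8-trimethoxychroman-3-yl]-5,6-dimethoxybenzene-1,4-diol | COc1cc2c(c(OC)c1OC)OC[C@H](c1cc(O)c(OC)c(OC)c1O)[C@H]2O[Si](C)(C)C(C)(C)C
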